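Eudesmane numbering is used. Ring B (C5–C6–C7–C8–C9–C10) is cut at C9–C10 and C5–C6, a cyclohexene retron. One BF3-directed Diels–Alder reaction joins 2-methoxy-5-methyl-1,4-benzoquinone (ring A with the C10 methyl, the C3 oxygen and a C4 carbonyl) to a 2-substituted butadiene that carries C6–C9 and the C11–C12 acetate arm; it forms both bonds and the quaternary C10. The quinone C1 carbonyl is a temporary activating and regiodirecting group, deleted later by vinylogous-ester transposition, which also unveils the C3 ketone. Enol triflate methylation installs C15, a lipase parts the antipodes at the C3 alcohol, and a singlet-oxygen ene reaction on C4=C5 gives the 5α-hydroperoxide last.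

Key step: step 2

Remark: 1, 2, 5 and 19 are taken as commercial; the cycloaddition is planned racemic (neither quinone face is biased), so 6–13 are racemates drawn as the enantiomer that is carried on, and the single enantiomer is secured in step 8.

Step 1
Reactants: 1 buta-2,3-dien-1-ol; 2 trimethyl orthoacetate
Product: 4 methyl 3-methylidenepent-4-enoate, via ketene acetal 3 (not isolated)
Conditions: 2 (excess), EtCO2H (cat.), 125 °C, MeOH distilled off
Reagents that add atoms: none
Why: Johnson–Claisen rearrangement, in which the mixed ketene acetal of the allenylmethyl alcohol shifts [3,3] onto the central allene carbon and so turns the allene into the 2-substituted 1,3-diene.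

Step 2
Reactants: 4 methyl 3-methylidenepent-4-enoate; 5 2-methoxy-5-methyl-1,4-benzoquinone
Product: 6 (±)-cis Diels–Alder adduct (5-H and 10-methyl cis)
Conditions: BF3·OEt2 (30 mol%), CH2Cl2, −78 to −20 °C
Reagents that add atoms: none
Why: This is a concerted but asynchronous [4+2] cycloaddition; the closest known type is the Lewis acid-catalysed Diels–Alder reaction of a methoxy-p-benzoquinone with a 2-alkylbutadiene. BF3 should bind the more basic, vinylogous-ester carbonyl (C1, on the methyl-bearing C10), so C5 becomes the most electrophilic carbon and takes the diene terminus with the larger HOMO coefficient (C6, next to the substituted C7); this reverses the uncatalysed orientation and places the acetate arm on C7, 1,4 to C10. Ring B closes in one event that is suprafacial on both partners, C9–C10 and C5–C6 forming together through a boat-like six-membered transition state. C10 (quaternary, methyl) and C5 are set cis by the suprafacial addition; no face is preferred, so 6 is racemic, and only C10 is carried on because C5 is flattened in step 3. The step needs the C5=C10 alkene to react instead of C2=C3, which the donor methoxy group on C3 secures; endo/exo selectivity is immaterial because C7 is trigonal.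

Step 3
Reactants: 6 (±)-cis adduct
Product: 8 (±)-C4 enol triflate, via potassium enolate 7 (not isolated)
Conditions: KN(SiMe3)2, THF, −78 °C; then PhNTf2, −78 to 0 °C
Reagents that add atoms: N-phenylbis(trifluoromethanesulfonimide), O=S(=O)(N(c1ccccc1)S(=O)(=O)C(F)(F)F)C(F)(F)F
Why: Enolate O-sulfonylation; C5–H is the only enolisable position of the C4 ketone (C3 is trigonal, the C1 ketone has no α-hydrogen) and is more acidic than the ester CH2, so the C4=C5 enolate should form regiospecifically and be trapped on oxygen, which also erases the C5 stereocenter.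

Step 4
Reactants: 8 (±)-C4 enol triflate
Product: 9 (±)-4-methyl dienone vinylogous ester
Conditions: MeZnCl, Pd(PPh3)4 (5 mol%, zerovalent palladium), THF, 50 °C
Reagents that add atoms: methylzinc chloride, C[Zn]Cl
Why: Negishi cross-coupling of the enol triflate installs C15 on C4 and fixes the tetrasubstituted C4=C5 alkene, while the organozinc reagent leaves ketone, vinylogous ester and methyl ester untouched.

Step 5
Reactants: 9 (±)-4-methyl dienone vinylogous ester
Product: 11 (±)-1,4-dien-3-one, via allylic alcohol 10 (not isolated)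
Conditions: NaBH4, CeCl3·7H2O, MeOH, 0 °C to rt; then 1 M HCl, THF, rt
Reagents that add atoms: water, O
Why: Luche 1,2-reduction of the C1 carbonyl (the methyl ester is not reduced) followed by acid hydrolysis of the enol ether with loss of the allylic hydroxyl (Stork–Danheiser transposition) moves the carbonyl to C3, removes the oxygen from C1 and leaves the cross-conjugated C1=C2/C4=C5 dienone.

Step 6
Reactants: 11 (±)-1,4-dien-3-one
Product: 12 (±)-4-en-3-one with the 7β-acetate arm
Conditions: H2 (5 atm), RhCl(PPh3)3 (15 mol%), benzene–EtOH, 50 °C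
Reagents that add atoms: none
Why: Homogeneous hydrogenation; the rhodium catalyst should reduce the disubstituted C1=C2 and, more slowly, the trisubstituted C7=C8 alkene but not the tetrasubstituted C4=C5 enone alkene, and should deliver hydrogen to C7=C8 from the α face opposite the axial C10 methyl, which sets C7 with the acetate arm β (equatorial).

Step 7
Reactants: 12 (±)-4-en-3-one
Product: 13 (±)-3β-allylic alcohol
Conditions: NaBH4, CeCl3·7H2O, MeOH, −40 °C
Reagents that add atoms: none
Why: Luche reduction; 1,2-hydride attack on the enone from the α face (axial, anti to the C10 methyl) should give the equatorial 3β-alcohol and so set C3, and the ester is not reduced.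

Step 8
Reactants: 13 (±)-3β-allylic alcohol
Product: 14 (3S,7R,10S)-3β-allylic alcohol (single enantiomer)
Conditions: immobilised Burkholderia cepacia lipase, vinyl acetate, tert-butyl methyl ether, 30 °C, run to just beyond half conversion; chromatography
Reagents that add atoms: none
Why: Kinetic resolution by enantioselective transesterification with a lipase (serine hydrolase class); the enzyme should acetylate the (3R) antipode, whose large trigonal C4 flank and smaller CH2 flank fit the acyl-transfer site, and leave the (3S,7R,10S) alcohol, which is separated from the acetate.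

Step 9
Reactants: 14 (3S,7R,10S)-3β-allylic alcohol
Product: 18 3β-hydroxy acrylate, via dilithium enolate 15 (not isolated), via Mannich base 16 (not isolated), via ammonium iodide 17 (not isolated)
Conditions: LiN(iPr)2 (2.2 equiv), THF, −78 °C; CH2=NMe2+ I−, −78 to 0 °C; then MeI, MeOH, rt; then aq NaHCO3, CH2Cl2
Reagents that add atoms: dimethyl(methylidene)ammonium iodide, C=[N+](C)C.[I-]
Why: α-Methylenation of the ester by a Mannich reaction of its lithium enolate with the iminium salt, then N-methylation and E1cB loss of trimethylamine; the C3 alkoxide is a spectator and no stereocenter is touched.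

Step 10
Reactants: 18 3β-hydroxy acrylate; 19 angelic acid
Product: 21 3β-angelate, via mixed anhydride 20 (not isolated)
Conditions: 19, 2,4,6-trichlorobenzoyl chloride, Et3N, toluene, rt; then 18, 80 °C
Reagents that add atoms: none
Why: Yamaguchi esterification through the mixed anhydride acylates the hindered equatorial 3β-hydroxyl with retention at C3 and, run without a nucleophilic amine catalyst, should keep the (Z) geometry of the angelate.

Step 11
Reactants: 21 3β-angelate
Product: 22 target hydroperoxide
Conditions: O2 (1 atm), tetraphenylporphyrin (cat.), visible light, CH2Cl2, 0 °C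
Reagents that add atoms: oxygen, O=O
Why: Schenck ene reaction; singlet oxygen should attack only the electron-rich tetrasubstituted C4=C5 alkene (acrylate and angelate are electron-poor) from the α face opposite the C10 methyl and the 3β-ester, bond to C5 and take a hydrogen from the C15 methyl (the C3 hydrogen is deactivated by the geminal acyloxy group), which sets C5 (5α-OOH) and shifts the alkene to C4=C15, the 4α-hydroperoxy-5-ene isomer from abstraction at C6 being removed by chromatography.

Compound list (naphthalene locants in the names: C2 = eudesmane C7, C4a = C10, C5 = C1, C7 = C3, C8 = C4, C8a = C5)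

1 | buta-2,3-dien-1-ol | C=C=CCO | starting material
2 | trimethyl orthoacetate (1,1,1-trimethoxyethane) | CC(OC)(OC)OC | starting material
3 | 1-(buta-2,3-dien-1-yloxy)-1-methoxyethene (mixed ketene acetal) | C=C(OC)OCC=C=C | intermediate
4 | methyl 3-methylidenepent-4-enoate | C=CC(=C)CC(=O)OC | intermediate
5 | 2-methoxy-5-methylcyclohexa-2,5-diene-1,4-dione (2-methoxy-5-methyl-1,4-benzoquinone) | COC1=CC(=O)C(C)=CC1=O | starting material
6 | (±)-methyl 2-[(4aR*,8aS*)-7-methoxy-4a-methyl-5,8-dioxo-1,4,4a,5,8,8a-hexahydronaphthalen-2-yl]acetate (cis-fused, racemic) | COC(=O)CC1=CC[C@@]2(C)C(=O)C=C(OC)C(=O)[C@H]2C1 | intermediate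
7 | potassium enolate of 6 (C4–O−, C4=C5; racemic) | [K+].COC(=O)CC1=CC[C@@]2(C)C(=O)C=C(OC)C([O-])=C2C1 | intermediate
8 | (±)-methyl 2-[(4aR*)-7-methoxy-4a-methyl-5-oxo-8-(trifluoromethanesulfonyloxy)-1,4,4a,5-tetrahydronaphthalen-2-yl]acetate | COC(=O)CC1=CC[C@@]2(C)C(=O)C=C(OC)C(OS(=O)(=O)C(F)(F)F)=C2C1 | intermediate
9 | (±)-methyl 2-[(4aR*)-7-methoxy-4a,8-dimethyl-5-oxo-1,4,4a,5-tetrahydronaphthalen-2-yl]acetate | COC(=O)CC1=CC[C@@]2(C)C(=O)C=C(OC)C(C)=C2C1 | intermediate
10 | (±)-methyl 2-[(4aR*)-5-hydroxy-7-methoxy-4a,8-dimethyl-1,4,4a,5-tetrahydronaphthalen-2-yl]acetate (epimers at the carbinol carbon) | COC(=O)CC1=CC[C@@]2(C)C(O)C=C(OC)C(C)=C2C1 | intermediate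
11 | (±)-methyl 2-[(4aS*)-4a,8-dimethyl-7-oxo-1,4,4a,7-tetrahydronaphthalen-2-yl]acetate | COC(=O)CC1=CC[C@@]2(C)C=CC(=O)C(C)=C2C1 | intermediate
12 | (±)-methyl 2-[(2R*,4aS*)-4a,8-dimethyl-7-oxo-1,2,3,4,4a,5,6,7-octahydronaphthalen-2-yl]acetate | COC(=O)C[C@@H]1CC[C@@]2(C)CCC(=O)C(C)=C2C1 | intermediate
13 | (±)-methyl 2-[(2R*,4aS*,7S*)-7-hydroxy-4a,8-dimethyl-1,2,3,4,4a,5,6,7-octahydronaphthalen-2-yl]acetate (racemic) | COC(=O)C[C@@H]1CC[C@@]2(C)CC[C@H](O)C(C)=C2C1 | intermediate
14 | methyl 2-[(2R,4aS,7S)-7-hydroxy-4a,8-dimethyl-1,2,3,4,4a,5,6,7-octahydronaphthalen-2-yl]acetate (single enantiomer; eudesmane 3S,7R,10S) | COC(=O)C[C@@H]1CC[C@@]2(C)CC[C@H](O)C(C)=C2C1 | intermediate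
15 | dilithium alkoxide ester enolate of 14 | [Li+].[Li+].COC([O-])=C[C@@H]1CC[C@@]2(C)CC[C@H]([O-])C(C)=C2C1 | intermediate
16 | methyl 3-(dimethylamino)-2-[(2R,4aS,7S)-7-hydroxy-4a,8-dimethyl-1,2,3,4,4a,5,6,7-octahydronaphthalen-2-yl]propanoate (epimers at the ester α-carbon) | COC(=O)C(CN(C)C)[C@@H]1CC[C@@]2(C)CC[C@H](O)C(C)=C2C1 | intermediate
17 | N,N,N-trimethylammonium iodide of 16 | COC(=O)C(C[N+](C)(C)C)[C@@H]1CC[C@@]2(C)CC[C@H](O)C(C)=C2C1.[I-] | intermediate
18 | methyl 2-[(2R,4aS,7S)-7-hydroxy-4a,8-dimethyl-1,2,3,4,4a,5,6,7-octahydronaphthalen-2-yl]prop-2-enoate | C=C(C(=O)OC)[C@@H]1CC[C@@]2(C)CC[C@H](O)C(C)=C2C1 | intermediate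
19 | angelic acid, (2Z)-2-methylbut-2-enoic acid | C/C=C(/C)C(=O)O | starting material
20 | (2Z)-2-methylbut-2-enoic 2,4,6-trichlorobenzoic anhydride | C/C=C(/C)C(=O)OC(=O)c1c(Cl)cc(Cl)cc1Cl | intermediate
21 | methyl 2-[(2R,4aS,7S)-4a,8-dimethyl-7-{[(2Z)-2-methylbut-2-enoyl]oxy}-1,2,3,4,4a,5,6,7-octahydronaphthalen-2-yl]prop-2-enoate | C=C(C(=O)OC)[C@@H]1CC[C@@]2(C)CC[C@H](OC(=O)/C(C)=C\C)C(C)=C2C1 | intermediate
22 | methyl 2-[(2R,4aS,7S,8aS)-8a-hydroperoxy-4a-methyl-8-methylidene-7-{[(2Z)-2-methylbut-2-enoyl]oxy}decahydronaphthalen-2-yl]prop-2-enoate (eudesmane 3S,5S,7R,10S) | C=C(C(=O)OC)[C@@H]1CC[C@@]2(C)CC[C@H](OC(=O)/C(C)=C\C)C(=C)[C@]2(OO)C1 | target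

Total step count: 11. Longest linear sequence: 11 steps (1 → 4 → 6 → 8 → 9 → 11 → 12 → 13 → 14 → 18 → 21 → 22).

Steps most likely to fail

Step 2. BF3 may not discriminate cleanly between the two quinone carbonyls, so that the diene adds in both orientations and regiocontrol (arm on C7 versus C8) is lost. Fallback: the C4 carbonyl is masked so that the C1 carbonyl alone can direct. 4,5-Dimethoxy-2-methylphenol is oxidised with PhI(OAc)2 in MeOH to the quinone monoketal 4,4,5-trimethoxy-2-methylcyclohexa-2,5-dien-1-one F1. Its methyl-bearing enone alkene (the other alkene is a vinylogous ester) takes up diene 4 on heating in toluene in a sealed tube and should give the ketal adduct F2 with the arm 1,4 to C10. Oxalic acid in wet THF then unmasks the C4 ketone. This fallback sets out from diene 4 and comes back to the route at adduct 6.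

Step 5. Hydride delivery to the hindered, electron-rich C1 carbonyl may be too slow under conditions mild enough to spare the methyl ester. Fallback: from 9, LiAlH4 in THF at 0 °C reduces both the C1 carbonyl and the ester to the diol F3 (not isolated). 1 M HCl then effects the transposition to the 2-hydroxyethyl dienone F4. CrO3/H2SO4 in acetone oxidises the primary alcohol to the dienone acetic acid F5, and Me3SiCHN2 in MeOH restores the methyl ester. This fallback sets out from 9 and comes back at 11.

Step 6. The trisubstituted C7=C8 alkene may resist the rhodium catalyst, or forcing conditions may erode the facial selectivity at C7. Fallback: the two alkenes are reduced at different stages. From 9, H2 (1 atm) over Pd/C in EtOAc saturates C7=C8 first, from the α face, to give the 7,8-dihydro vinylogous ester F6; the ring-A alkenes are tetrasubstituted or enol-ether deactivated. The reduction–transposition of step 5 (NaBH4/CeCl3, then HCl) passes through the allylic alcohol F7 to the ring-B-saturated 1,4-dien-3-one F8. RhCl(PPh3)3 under 1 atm H2 then reduces only the disubstituted C1=C2 alkene. This fallback sets out from 9 and comes back at 12.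

Further compounds
F1 | step 2 | 4,4,5-trimethoxy-2-methylcyclohexa-2,5-dien-1-one | COC1=CC(=O)C(C)=CC1(OC)OC
F2 | step 2 | (±)-methyl 2-[(4aR*,8aS*)-7,8,8-trimethoxy-4a-methyl-5-oxo-1,4,4a,5,8,8a-hexahydronaphthalen-2-yl]acetate | COC(=O)CC1=CC[C@@]2(C)C(=O)C=C(OC)C(OC)(OC)[C@H]2C1
F3 | step 5 | (±)-(4aR*)-6-(2-hydroxyethyl)-3-methoxy-4,8a-dimethyl-1,5,8,8a-tetrahydronaphthalen-1-ol (epimers at the carbinol carbon) | OCCC1=CC[C@@]2(C)C(O)C=C(OC)C(C)=C2C1
F4 | step 5 | (±)-(4aS*)-7-(2-hydroxyethyl)-1,4a-dimethyl-5,8-dihydronaphthalen-2(4aH)-one | OCCC1=CC[C@@]2(C)C=CC(=O)C(C)=C2C1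
F5 | step 5 | (±)-2-[(4aS*)-4a,8-dimethyl-7-oxo-1,4,4a,7-tetrahydronaphthalen-2-yl]acetic acid | OC(=O)CC1=CC[C@@]2(C)C=CC(=O)C(C)=C2C1
F6 | step 6 | (±)-methyl 2-[(2R*,4aR*)-7-methoxy-4a,8-dimethyl-5-oxo-1,2,3,4,4a,5-hexahydronaphthalen-2-yl]acetate | COC(=O)C[C@@H]1CC[C@@]2(C)C(=O)C=C(OC)C(C)=C2C1
F7 | step 6 | (±)-methyl 2-[(2R*,4aR*)-5-hydroxy-7-methoxy-4a,8-dimethyl-1,2,3,4,4a,5-hexahydronaphthalen-2-yl]acetate (epimers at the carbinol carbon) | COC(=O)C[C@@H]1CC[C@@]2(C)C(O)C=C(OC)C(C)=C2C1
F8 | step 6 | (±)-methyl 2-[(2R*,4aS*)-4a,8-dimethyl-7-oxo-1,2,3,4,4a,7-hexahydronaphthalen-2-yl]acetate | COC(=O)C[C@@H]1CC[C@@]2(C)C=CC(=O)C(C)=C2C1
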